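The numbers in the tables were computed with constants of no real substance.

Time comes first here: epsilon and delta are both read at 12 min, and they differ in how long Sbt is fed.

| setting | maple | larch | epsilon | delta |
|---|---|---|---|---|
| Sbt | 0.54 M (fed, over 12 s) | 1.2 M (fed, over 12 s) | 0.80 M (fed, over 12 s) | 0.80 M (fed, over 6.0 s) |
| Tsp | 2.3 mol% | 2.3 mol% | 2.3 mol% | 2.3 mol% |
| remark | run made earlier; the fed solution adds 0.10 times the starting volume | run made earlier; the fed solution adds 0.10 times the starting volume | the fed solution adds 0.10 times the starting volume | the fed solution adds 0.10 times the starting volume |
| time |  |  | 12 min | 12 min |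

- maple (time / min: Sbt2 / %): 1.00: 7; 1.33: 14; 2.00: 25; 3.00: 37; 5.00: 60; 8.00: 86; 12.0: 94
- larch (time / min: Sbt2 / %): 1.00: 28; 1.33: 35; 2.00: 55; 3.00: 73; 5.00: 92; 8.00: 98; 12.0: 96

(scatter of a reading: 2 percentage points)

1. which of the two ends with the longer chains by the average number of monomer units in a chain (chains begun, living or dead) ("neither" if they lie within 10%) (epsilon / delta / neither)
2. average number of monomer units in a chain (chains begun, living or dead) at the end, epsilon
3. average number of monomer units in a chain (chains begun, living or dead) at the end, delta

- charges are per starting volume, the dose included; the dosed solution carries all of it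
- the average divides the monomer in chains by the number of chains begun, living and dead together
- the earlier runs do not show the number of chains; that part of a forecast is a guess

A bench rule counts turnovers: if each Tsp begins one chain, length is conversion times the turnover count, the Sbt charged per Tsp charged (the target degree of polymerisation), 43.5. The maple run ends at 94% and the larch run at 96%, so the reckoning made here gives 40.9 to 41.7 for a charge between them. The doses should not separate the flasks, since the dosing time of epsilon, 12 s, is much shorter than the run of 12 min.

The rule stops where Tsp has not begun a chain. At 1.00 min the larch reading is 4.00 times the maple reading on 2.22 times the charge. At equal loading, chains begun at once would give the ratio of the charges, whereas chains still being begun push it towards the square, 4.94. This ratio lies between the two, and with a scatter of 2 percentage points on readings of 7% and 28% it cannot tell them apart. Taking one Tsp to begin one chain and some Tsp perhaps none, the count is a floor for the length. How far above it the length lies is a guess.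

The forecast gives neither, with 45 for epsilon and 45 for delta: “Incomplete initiation could push it somewhat higher”.

The flasks give neither, with 52.3 for epsilon and 51.5 for delta.

    Sbt + Tsp → Tsp2 + Sbt2 (k = 0.0300 M⁻¹ s⁻¹)
    Sbt + Tsp2 → Sbt2 + Tsp2, rate k2*[Tsp2]*[Sbt] (k = 0.460 M⁻¹ s⁻¹)
    2 Tsp → Zed (k = 0.210 M⁻¹ s⁻¹)

Delta stands 1.20 times above its count, which puts the chains begun at 0.832 of the Tsp charged. At 12 min the delta flask holds 0.0139 M Tsp2 and 0.00132 M Zed, and 1.3% of its Sbt is left. Ten times the time changes little: at 120 min epsilon reads 53.1 and delta 52.2.

Delta read at 5.0 min has 80.3% Sbt2, so the count gives 34.9, and the same factor raises this to 41.9. The computed length there is 42.4.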